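The plan rests on cutting the butenolide (C13–C16 and the ring oxygen) at its allylic O–C15 bond. C15 ends the C13=C14 unit that carries the C16 carbonyl, so the ring is the cycloisomer of a 2-alkylbuta-2,3-dienoate. Gold trichloride should make the ester carbonyl oxygen close onto the allene terminus, creating the O–C15 bond, the conjugated C13=C14 bond and the lactone in one operation, with loss of isobutene. The precursor is an open-chain tert-butyl allenoate, made by α-alkylating tert-butyl but-2-ynoate with a C12 iodide. The iodide is carved from (+)-podocarpic acid, which already holds C4, C5 and C10, by opening ring C and excising one ring carbon.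

Key step: step 11

Remark on the chemistry: (+)-podocarpic acid and tert-butyl but-2-ynoate are taken as catalogue compounds. Labdane numbering is used for the target and the seco compounds (C15 = ring OCH2, C16 = lactone C=O, C17 = CH2O carbon on C8); podocarpane numbering is used for the tricyclic compounds, whose C14 becomes C17 and whose C13 is removed.

Step 1
Reactants: 1 (+)-podocarpic acid; 2 dimethyl sulfate
Product: 3 O-methylpodocarpic acid (12-methoxypodocarpa-8,11,13-trien-19-oic acid; 4β-CO2H, 4α-CH3, 5α-H, 10β-CH3)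
Conditions: Me2SO4 (1.1 equiv), NaOH (2.2 equiv), H2O/MeOH, 0 °C → rt
Reagents that add atoms: dimethyl sulfate, COS(=O)(=O)OC
Why: Williamson O-methylation, in which the phenoxide is far more nucleophilic in aqueous base than the hindered axial C19 carboxylate, so one equivalent of the sulfate should methylate O12 only and no stereocentre is touched.

Step 2
Reactants: 3 O-methylpodocarpic acid; 4 water
Product: 7 12-oxo-8β-podocarp-9(11)-en-19-oic acid, via dienol ether acid 5 (not isolated), via unconjugated enone acid 6 (not isolated)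
Conditions: Li, NH3(l), THF, t-BuOH, −78 → −33 °C; NH4Cl; then 2 M HCl, THF, 50 °C
Reagents that add atoms: water, O
Why: Birch reduction leaves the donor-bearing carbons C8, C9 and C12 sp2 (8,12-diene), and aqueous acid hydrolyses the enol ether and moves C8=C9 into conjugation as C9=C11, the reversible dienol step placing H8 on the β face so that C14 sits equatorial on ring B, away from the axial C20 methyl.

Step 3
Reactants: 7 12-oxo-8β-podocarp-9(11)-en-19-oic acid
Product: 8 12-oxo-8β,9α-podocarpan-19-oic acid (trans-anti-trans)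
Conditions: Li, NH3(l), THF, −78 °C; NH4Cl
Reagents that add atoms: none
Why: dissolving-metal conjugate reduction of the enone, in which the C9 carbanion is protonated axially on the α face, anti to the C20 methyl, to give the more stable trans B/C fusion (9α-H), the lithium enolate returning the ketone on quench.

Step 4
Reactants: 8 12-oxo-8β,9α-podocarpan-19-oic acid; 9 tert-butyl 2,2,2-trichloroacetimidate
Product: 10 tert-butyl 12-oxo-8β,9α-podocarpan-19-oate
Conditions: BF3·OEt2 (cat.), CH2Cl2/cyclohexane, rt
Reagents that add atoms: tert-butyl 2,2,2-trichloroacetimidate, CC(C)(C)OC(=N)C(Cl)(Cl)Cl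
Why: acid-catalysed tert-butylation by the imidate runs through the tert-butyl cation and attack by the carboxyl oxygen, so the shielding of the axial C19 carbonyl carbon does not matter and no stereocentre is involved.

Step 5
Reactants: 10 tert-butyl 12-oxo-8β,9α-podocarpan-19-oate
Product: 12 tert-butyl 12-oxo-8β,9α-podocarp-13-en-19-oate, via silyl enol ether 11 (not isolated)
Conditions: LiN(iPr)2, THF, −78 °C; TMSCl; then Pd(OAc)2 (1.05 equiv), MeCN, rt
Reagents that add atoms: none
Why: Saegusa–Ito oxidation, in which kinetic deprotonation of the ring C ketone occurs at C13, away from the ring-fusion carbon C9 (as in trans-2-decalones and 3-oxo-5α-steroids), and palladation of the silyl enol ether followed by β-hydride elimination of H14 gives the C13=C14 enone.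

Step 6
Reactants: 12 tert-butyl 12-oxo-8β,9α-podocarp-13-en-19-oate; 13 ozone
Product: 15 tert-butyl 13,14,15,16-tetranorlabdan-12,17-olid-19-oate (trans-fused δ-lactone C12(=O)–O–C17; 8β-H, 9α-H), via aldehyde acid 14 (not isolated)
Conditions: O3, CH2Cl2/MeOH, −78 °C; warm to 0 °C; NaBH4, 0 °C → rt; 1 M HCl
Reagents that add atoms: ozone, [O-][O+]=O
Why: abnormal ozonolysis of an α,β-unsaturated ketone cleaves C13=C14 and degrades the α-keto carbonyl fragment so that C13 leaves as formic acid and C12 becomes a carboxyl, after which NaBH4 reduces the C14 aldehyde and acid closes the δ-lactone, C8 keeping (or, at the aldehyde stage, equilibrating to) its equatorial one-carbon branch.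

Step 7
Reactants: 15 tert-butyl 13,14,15,16-tetranorlabdan-12,17-olid-19-oate; 16 lithium hydroxide; 17 tert-butyldimethylsilyl chloride
Product: 20 17-(tert-butyldimethylsilyloxy)-19-tert-butoxy-19-oxo-13,14,15,16-tetranorlabdan-12-oic acid, via lithium hydroxy carboxylate 18 (not isolated), via bis-silyl derivative 19 (not isolated)
Conditions: LiOH, THF/H2O, rt; evaporate to dryness; TBSCl, imidazole, DMF, rt; then K2CO3, MeOH/THF/H2O, rt; citric acid to pH 4
Reagents that add atoms: lithium hydroxide, [Li+].[OH-]; tert-butyldimethylsilyl chloride, CC(C)(C)[Si](C)(C)Cl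
Why: saponification opens the lactone, silylation of the dry salt protects O17 and gives a silyl ester, and the much more labile silyl ester is hydrolysed selectively by carbonate in aqueous methanol, while the hindered tert-butyl ester is inert to all three operations.

Step 8
Reactants: 20 17-(tert-butyldimethylsilyloxy)-19-tert-butoxy-19-oxo-13,14,15,16-tetranorlabdan-12-oic acid
Product: 21 tert-butyl 12-hydroxy-17-(tert-butyldimethylsilyloxy)-13,14,15,16-tetranorlabdan-19-oate
Conditions: BH3·THF, THF, 0 °C → rt; H2O
Reagents that add atoms: none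
Why: borane reduces the carboxylic acid chemoselectively through its acyloxyborane, leaving the tert-butyl ester and the silyl ether untouched.

Step 9
Reactants: 21 tert-butyl 12-hydroxy-17-(tert-butyldimethylsilyloxy)-13,14,15,16-tetranorlabdan-19-oate; 22 iodine
Product: 23 tert-butyl 12-iodo-17-(tert-butyldimethylsilyloxy)-13,14,15,16-tetranorlabdan-19-oate
Conditions: I2, PPh3, imidazole, CH2Cl2, 0 °C → rt
Reagents that add atoms: iodine, II
Why: Appel-type iodination (Garegg–Samuelsson conditions) of the unhindered primary alcohol through its alkoxyphosphonium salt and SN2 displacement by iodide.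

Step 10
Reactants: 23 tert-butyl 12-iodo-17-(tert-butyldimethylsilyloxy)-13,14,15,16-tetranorlabdan-19-oate; 24 tert-butyl but-2-ynoate
Product: 26 di-tert-butyl 17-(tert-butyldimethylsilyloxy)labda-13,14-diene-16,19-dioate (a 2-substituted buta-2,3-dienoate; C13=C14=C15H2), via lithium cumulenolate 25 (not isolated)
Conditions: 24 (3 equiv), LiN(iPr)2 (3 equiv), THF/DMPU, −78 °C; then 23, −78 → −30 °C
Reagents that add atoms: tert-butyl but-2-ynoate, CC#CC(=O)OC(C)(C)C
Why: deconjugative α-alkylation of a 2-alkynoate, in which the amide base removes a γ-proton of the butynoate and the resulting cumulenolate is alkylated at its α-carbon by the primary iodide (SN2) to give the allenoate directly, with no stereocentre formed.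

Step 11
Reactants: 26 di-tert-butyl 17-(tert-butyldimethylsilyloxy)labda-13,14-diene-16,19-dioate
Product: 27 tert-butyl 17-(tert-butyldimethylsilyloxy)labd-13-en-16,15-olid-19-oate
Conditions: AuCl3 (5 mol %), CH2Cl2, rt
Reagents that add atoms: none
Why: Trivalent gold coordinates the terminal C14=C15 π bond of the allene and the C16 ester carbonyl oxygen attacks C15 anti to gold, which forms the O–C15 bond and gives a 2-tert-butoxyfuranylium species carrying gold on C14; loss of the tert-butyl cation as isobutene unveils the lactone carbonyl and protodeauration at C14 releases the catalyst. The closest known reaction type is the gold- or silver-catalysed cycloisomerisation of 2,3-allenoic acids and their tert-butyl esters to 2(5H)-furanones. The furanone ring closes in the 5-endo-trig mode, the former allene bond C13=C14 ending up inside the ring in conjugation with C16=O. No stereocentre is formed. The step needs regioselectivity for C15 over the central carbon C14 and chemoselectivity for the allenoate ester over the C19 ester; ring size secures the first (attack at C14 would give a four-membered lactone), and the second holds because only the C16 carbonyl oxygen lies within reach of an activated π bond, the C19 ester and O17 being too remote.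

Step 12
Reactants: 27 tert-butyl 17-(tert-butyldimethylsilyloxy)labd-13-en-16,15-olid-19-oate
Product: 28 (4S,5R,8R,9S,10R)-17-hydroxylabd-13-en-16,15-olid-19-oic acid (target)
Conditions: TFA/CH2Cl2/H2O (10:10:1), 0 °C → rt; then NaHCO3, MeOH/H2O; acidify to pH 3
Reagents that add atoms: none
Why: acidolysis, in which the C19 tert-butyl ester cleaves by alkyl–oxygen fission (loss of isobutene, independent of the hindrance at C4) and the primary silyl ether is protodesilylated, the acid-stable butenolide surviving and the bicarbonate wash removing any O17 trifluoroacetate.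

Compound list
1 | (+)-podocarpic acid, (4S,5R,10S)-12-hydroxypodocarpa-8,11,13-trien-19-oic acid (4β-CO2H axial, 4α-CH3, 5α-H, 10β-CH3) | C[C@]12CCC[C@](C)(C(=O)O)[C@@H]1CCc1ccc(O)cc12 | starting material
2 | dimethyl sulfate | COS(=O)(=O)OC | starting material
3 | O-methylpodocarpic acid, 12-methoxypodocarpa-8,11,13-trien-19-oic acid | C[C@]12CCC[C@](C)(C(=O)O)[C@@H]1CCc1ccc(OC)cc12 | intermediate
4 | water | O | starting material
5 | 12-methoxypodocarpa-8,12-dien-19-oic acid (dienol ether) | C[C@]12CCC[C@](C)(C(=O)O)[C@@H]1CCC1=C2CC(OC)=CC1 | intermediate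
6 | 12-oxopodocarp-8-en-19-oic acid (unconjugated enone) | C[C@]12CCC[C@](C)(C(=O)O)[C@@H]1CCC1=C2CC(=O)CC1 | intermediate
7 | 12-oxo-8β-podocarp-9(11)-en-19-oic acid | C[C@]12CCC[C@](C)(C(=O)O)[C@@H]1CC[C@H]1CCC(=O)C=C12 | intermediate
8 | 12-oxo-8β,9α-podocarpan-19-oic acid | C[C@]12CCC[C@](C)(C(=O)O)[C@@H]1CC[C@H]1CCC(=O)C[C@@H]12 | intermediate
9 | tert-butyl 2,2,2-trichloroacetimidate | CC(C)(C)OC(=N)C(Cl)(Cl)Cl | starting material
10 | tert-butyl 12-oxo-8β,9α-podocarpan-19-oate | C[C@]12CCC[C@](C)(C(=O)OC(C)(C)C)[C@@H]1CC[C@H]1CCC(=O)C[C@@H]12 | intermediate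
11 | tert-butyl 12-(trimethylsilyloxy)-8β,9α-podocarp-12-en-19-oate | C[C@]12CCC[C@](C)(C(=O)OC(C)(C)C)[C@@H]1CC[C@H]1CC=C(O[Si](C)(C)C)C[C@@H]12 | intermediate
12 | tert-butyl 12-oxo-8β,9α-podocarp-13-en-19-oate | C[C@]12CCC[C@](C)(C(=O)OC(C)(C)C)[C@@H]1CC[C@H]1C=CC(=O)C[C@@H]12 | intermediate
13 | ozone | [O-][O+]=O | starting material
14 | 19-tert-butoxy-17,19-dioxo-13,14,15,16-tetranorlabdan-12-oic acid (8β-H, 9α-H; C17 aldehyde equatorial on C8) | C[C@]12CCC[C@](C)(C(=O)OC(C)(C)C)[C@@H]1CC[C@@H](C=O)[C@@H]2CC(=O)O | intermediate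
15 | tert-butyl 13,14,15,16-tetranorlabdan-12,17-olid-19-oate (8β-H, 9α-H, trans-fused δ-lactone) | C[C@]12CCC[C@](C)(C(=O)OC(C)(C)C)[C@@H]1CC[C@H]1COC(=O)C[C@@H]12 | intermediate
16 | lithium hydroxide | [Li+].[OH-] | starting material
17 | tert-butyldimethylsilyl chloride | CC(C)(C)[Si](C)(C)Cl | starting material
18 | lithium 19-tert-butoxy-17-hydroxy-19-oxo-13,14,15,16-tetranorlabdan-12-oate | C[C@]12CCC[C@](C)(C(=O)OC(C)(C)C)[C@@H]1CC[C@@H](CO)[C@@H]2CC(=O)[O-].[Li+] | intermediate
19 | tert-butyldimethylsilyl 19-tert-butoxy-17-(tert-butyldimethylsilyloxy)-19-oxo-13,14,15,16-tetranorlabdan-12-oate | C[C@]12CCC[C@](C)(C(=O)OC(C)(C)C)[C@@H]1CC[C@@H](CO[Si](C)(C)C(C)(C)C)[C@@H]2CC(=O)O[Si](C)(C)C(C)(C)C | intermediate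
20 | 17-(tert-butyldimethylsilyloxy)-19-tert-butoxy-19-oxo-13,14,15,16-tetranorlabdan-12-oic acid | C[C@]12CCC[C@](C)(C(=O)OC(C)(C)C)[C@@H]1CC[C@@H](CO[Si](C)(C)C(C)(C)C)[C@@H]2CC(=O)O | intermediate
21 | tert-butyl 12-hydroxy-17-(tert-butyldimethylsilyloxy)-13,14,15,16-tetranorlabdan-19-oate | C[C@]12CCC[C@](C)(C(=O)OC(C)(C)C)[C@@H]1CC[C@@H](CO[Si](C)(C)C(C)(C)C)[C@@H]2CCO | intermediate
22 | iodine | II | starting material
23 | tert-butyl 12-iodo-17-(tert-butyldimethylsilyloxy)-13,14,15,16-tetranorlabdan-19-oate | C[C@]12CCC[C@](C)(C(=O)OC(C)(C)C)[C@@H]1CC[C@@H](CO[Si](C)(C)C(C)(C)C)[C@@H]2CCI | intermediate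
24 | tert-butyl but-2-ynoate | CC#CC(=O)OC(C)(C)C | starting material
25 | lithium 1-tert-butoxybuta-1,2,3-trien-1-olate (cumulenolate) | [Li+].[O-]C(OC(C)(C)C)=C=C=C | intermediate
26 | di-tert-butyl 17-(tert-butyldimethylsilyloxy)labda-13,14-diene-16,19-dioate (8β-H, 9α-H) | C[C@]12CCC[C@](C)(C(=O)OC(C)(C)C)[C@@H]1CC[C@@H](CO[Si](C)(C)C(C)(C)C)[C@@H]2CCC(=C=C)C(=O)OC(C)(C)C | intermediate
27 | tert-butyl 17-(tert-butyldimethylsilyloxy)labd-13-en-16,15-olid-19-oate | C[C@]12CCC[C@](C)(C(=O)OC(C)(C)C)[C@@H]1CC[C@@H](CO[Si](C)(C)C(C)(C)C)[C@@H]2CCC1=CCOC1=O | intermediate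
28 | (4S,5R,8R,9S,10R)-17-hydroxylabd-13-en-16,15-olid-19-oic acid | C[C@]12CCC[C@](C)(C(=O)O)[C@@H]1CC[C@@H](CO)[C@@H]2CCC1=CCOC1=O | target

Total step count: 12. Longest linear sequence: 12 steps (1 → 28).

Steps most likely to fail

Step 10. The SN2 reaction of the unactivated iodide may be slow, so that the cumulenolate instead adds to unreacted ynoate or to the allenoate already formed. The fallback sets out from iodide 23. Heating 23 with tert-butyl (triphenylphosphoranylidene)acetate (2 equiv, toluene, 90 °C) should give, by C-alkylation and transylidation, the α-alkylated stabilised ylide tert-butyl 17-(tert-butyldimethylsilyloxy)-13-(triphenylphosphoranylidene)-14,15-dinorlabdane-16,19-dioate F1. Wittig reaction of this ylide with ketene, made in the flask from acetyl chloride and Et3N (CH2Cl2, 0 °C → rt), should come back to the route at allenoate 26.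

Step 11. Attack on the unsubstituted allene terminus may be sluggish, so that Lewis-acid-induced loss of the silyl ether or hydration of the allene competes. The fallback sets out from allenoate 26. Iodolactonisation (I2, MeCN/H2O, rt) should close the same O–C15 bond by electrophilic activation, with iodine on C14 and loss of the tert-butyl group, to give tert-butyl 14-iodo-17-(tert-butyldimethylsilyloxy)labd-13-en-16,15-olid-19-oate F2. Reductive removal of the vinylic iodine (Zn dust, AcOH, rt) should come back to the route at butenolide 27.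

Step 6. The degradation of the α-keto carbonyl fragment may stay incomplete (normal instead of abnormal ozonolysis), so that borohydride work-up gives over-reduced polyol mixtures. The fallback sets out from enone 12. RuCl3 (cat.)/NaIO4 (CCl4/MeCN/H2O, rt) should cleave C13=C14 exhaustively, C13 leaving as CO2, to give 19-tert-butoxy-19-oxo-13,14,15,16-tetranorlabdane-12,17-dioic acid F3. BH3·THF should reduce both acids to tert-butyl 12,17-dihydroxy-13,14,15,16-tetranorlabdan-19-oate F4. TEMPO (cat.)/PhI(OAc)2 (CH2Cl2, rt) should oxidise the less hindered C12 carbinol first and the resulting lactol onward, which comes back to the route at lactone 15.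

Further compounds
F1 | step 10 | tert-butyl 17-(tert-butyldimethylsilyloxy)-13-(triphenylphosphoranylidene)-14,15-dinorlabdane-16,19-dioate | C[C@]12CCC[C@](C)(C(=O)OC(C)(C)C)[C@@H]1CC[C@@H](CO[Si](C)(C)C(C)(C)C)[C@@H]2CCC(C(=O)OC(C)(C)C)=P(c1ccccc1)(c1ccccc1)c1ccccc1
F2 | step 11 | tert-butyl 14-iodo-17-(tert-butyldimethylsilyloxy)labd-13-en-16,15-olid-19-oate | C[C@]12CCC[C@](C)(C(=O)OC(C)(C)C)[C@@H]1CC[C@@H](CO[Si](C)(C)C(C)(C)C)[C@@H]2CCC1=C(I)COC1=O
F3 | step 6 | 19-tert-butoxy-19-oxo-13,14,15,16-tetranorlabdane-12,17-dioic acid | C[C@]12CCC[C@](C)(C(=O)OC(C)(C)C)[C@@H]1CC[C@@H](C(=O)O)[C@@H]2CC(=O)O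
F4 | step 6 | tert-butyl 12,17-dihydroxy-13,14,15,16-tetranorlabdan-19-oate | C[C@]12CCC[C@](C)(C(=O)OC(C)(C)C)[C@@H]1CC[C@@H](CO)[C@@H]2CCO
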